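**Plan**
1. Retrosynthesis: the twelve O–CH3 bonds are cut first (global demethylation). Ring C is then dismantled at C2–C3, C1–C6 and C3–C4 into an AB ethynyl ether (supplying C1 and C2) and a DE diazo ketone (supplying C3 to C6). Each half is finally cut at its aryl–O–aryl bond.
2. Enabling feature: ring C carries C1–O–ring B, C2–H, C3–OH, C4–OH, C5–O–ring D and C6–H. The C3 hydroxyl is meta to the C1 ether oxygen with unsubstituted C2 between them, and C4–O and C5–O follow C3 directly. This is the resorcinol monoether pattern that a vinylketene and an alkynyl ether assemble.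
3. Forward: rings A+B and D+E are joined first, each by aryl ether formation ortho to a formyl group (SNAr for A–O–B, Cu-catalysed Ullmann coupling for D–O–E) followed by Baeyer–Villiger oxidation to the ortho-aryloxy phenol.
4. The AB phenol becomes its ethynyl ether and the DE phenol is carried through a β-methoxyacrylate to the diazo ketone. Ring C is formed last, in the union of the halves, so neither hindered phenol on ring B or ring D is ever arylated.
5. Stereochemistry: the target has no stereocentre. The (Z) enol ether of the DE fragment disappears on aromatisation.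

Key step: step 11

Remark: 2-fluoro-4,6-dimethoxybenzaldehyde and 2-bromo-3,4,5-trimethoxybenzaldehyde are taken as purchasable building blocks.
Abbreviations used in names: ArAB = 2,4-dimethoxy-6-(2,4,6-trimethoxyphenoxy)phenyl; ArDE = 3,4,5-trimethoxy-2-(3,4,5-trimethoxyphenoxy)phenyl.

**Route**

Step 1
Reactants: 1 (2,4,6-trimethoxyphenol); 2 (2-fluoro-4,6-dimethoxybenzaldehyde)
Product: 3 AB aldehyde [2,4-dimethoxy-6-(2,4,6-trimethoxyphenoxy)benzaldehyde]
Conditions: Cs2CO3, DMSO, 110 °C, Ar
Reagents that add atoms: none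
Why: Nucleophilic aromatic substitution (SNAr): the fluorine ortho to the formyl group should be displaced by the phenoxide of 1 through a Meisenheimer adduct that the two methoxy groups, both meta to fluorine, do not destabilise, and addition–elimination at the C–F carbon tolerates the two ortho-methoxy groups of the nucleophile.

Step 2
Reactants: 3 (AB aldehyde)
Product: 5 AB phenol [2,4-dimethoxy-6-(2,4,6-trimethoxyphenoxy)phenol], via AB aryl formate 4 (not isolated)
Conditions: mCPBA, CH2Cl2, 0 °C to rt; aq. NaHCO3 wash; then K2CO3 (cat.), MeOH, rt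
Reagents that add atoms: mCPBA, OOC(=O)c1cccc(Cl)c1
Why: Baeyer–Villiger oxidation: in the Criegee adduct the electron-rich 2,4,6-trioxygenated aryl group migrates in preference to hydrogen to give formate 4, which catalytic methanolysis should cleave to the ortho-aryloxy phenol.

Step 3
Reactants: 5 (AB phenol); 6 (trichloroethylene)
Product: 8 AB dichlorovinyl ether [2-[(E)-1,2-dichloroethenoxy]-1,5-dimethoxy-3-(2,4,6-trimethoxyphenoxy)benzene], via dichloroacetylene 7 (not isolated)
Conditions: K2CO3, DMF, 70 °C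
Reagents that add atoms: none
Why: Elimination–addition: carbonate converts trichloroethylene into dichloroacetylene 7, to which the phenoxide adds in an anti sense, the standard entry to (E)-1,2-dichlorovinyl aryl ethers, and the linear electrophile is reached easily even by this doubly ortho-substituted phenoxide.

Step 4
Reactants: 8 (AB dichlorovinyl ether)
Product: 11 AB ethynyl ether [2-(ethynyloxy)-1,5-dimethoxy-3-(2,4,6-trimethoxyphenoxy)benzene], via chloroethynyl ether 9 (not isolated), via lithium alkynyl ether 10 (not isolated)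
Conditions: n-BuLi (2.2 equiv), THF, −78 °C; then MeOH, −78 °C; stored cold and used promptly
Reagents that add atoms: none
Why: Dehydrochlorination by the first equivalent of n-BuLi gives chloroalkyne 9, chlorine–lithium exchange with the second gives lithium alkynyl ether 10 and protonation releases the terminal ynol ether (the usual dichlorovinyl ether route to alkynyl ethers), while −78 °C keeps the base from metalating the ring positions that lie between two methoxy groups.

Step 5
Reactants: 12 (3,4,5-trimethoxyphenol); 13 (2-bromo-3,4,5-trimethoxybenzaldehyde)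
Product: 14 DE aldehyde [3,4,5-trimethoxy-2-(3,4,5-trimethoxyphenoxy)benzaldehyde]
Conditions: CuI (10 mol %), picolinic acid (20 mol %), K3PO4, DMSO, 90 °C, Ar
Reagents that add atoms: none
Why: Ullmann diaryl ether synthesis catalysed by CuI and picolinic acid: the bromide is activated by its ortho formyl group and phenol 12 carries no ortho substituent, as in the known couplings of 2-bromo-3,4,5-trimethoxybenzoyl units with phenols.

Step 6
Reactants: 14 (DE aldehyde)
Product: 16 DE phenol [3,4,5-trimethoxy-2-(3,4,5-trimethoxyphenoxy)phenol], via DE aryl formate 15 (not isolated)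
Conditions: mCPBA, CH2Cl2, 0 °C to rt; aq. NaHCO3 wash; then K2CO3 (cat.), MeOH, rt
Reagents that add atoms: mCPBA, OOC(=O)c1cccc(Cl)c1
Why: Baeyer–Villiger oxidation as in step 2: the aryl group bearing a para methoxy and an ortho aryloxy substituent should migrate in preference to hydrogen, and methanolysis of formate 15 frees the phenol on ring D next to the D–O–E ether.

Step 7
Reactants: 16 (DE phenol); 17 (methyl bromoacetate)
Product: 18 methyl 2-(ArDE-oxy)acetate
Conditions: K2CO3, acetone, reflux
Reagents that add atoms: none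
Why: Williamson ether synthesis: SN2 displacement of bromide from the α-bromo ester by the phenoxide of 16, which is hindered on one side only.

Step 8
Reactants: 18 (methyl 2-(ArDE-oxy)acetate)
Product: 20 methyl (Z)-3-methoxy-2-(ArDE-oxy)prop-2-enoate, via sodium formyl ester enolate 19 (not isolated)
Conditions: NaH, HCO2Me, DMF, 0 °C to rt; then Me2SO4, rt
Reagents that add atoms: methyl formate, COC=O; dimethyl sulfate, COS(=O)(=O)OC
Why: Crossed Claisen condensation with methyl formate at the only enolisable position gives the stabilised formyl ester enolate 19, which the hard electrophile Me2SO4 should alkylate on oxygen as in the standard β-methoxyacrylate synthesis, the methoxy group settling trans to the ester carbonyl, which here is the (Z) alkene.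

Step 9
Reactants: 20 (methyl (Z)-3-methoxy-2-(ArDE-oxy)prop-2-enoate)
Product: 22 (Z)-3-methoxy-2-(ArDE-oxy)prop-2-enoic acid, via lithium carboxylate 21 (not isolated)
Conditions: LiOH·H2O, THF/MeOH/H2O, rt; then 1 M HCl to pH 3, 0 °C
Reagents that add atoms: lithium hydroxide, [Li+].[OH-]
Why: Saponification of the methyl ester: the β-methoxyacrylate is a vinylogous carbonate whose β-carbon is a poor acceptor for hydroxide at room temperature, and brief cold acidification of carboxylate 21 should free the acid without hydrolysing the enol ether.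

Step 10
Reactants: 22 ((Z)-3-methoxy-2-(ArDE-oxy)prop-2-enoic acid)
Product: 24 DE diazo ketone [(Z)-1-diazo-4-methoxy-3-(ArDE-oxy)but-3-en-2-one], via acid chloride 23 (not isolated)
Conditions: (COCl)2, DMF (cat.), CH2Cl2, 0 °C to rt, evaporate; then CH2N2 (excess), Et2O/THF, 0 °C
Reagents that add atoms: diazomethane, C=[N+]=[N-]
Why: Acid chloride formation followed by acylation of diazomethane (first stage of the Arndt–Eistert sequence), a second equivalent of diazomethane removing HCl; the doubly oxygen-substituted, trisubstituted alkene is a poor dipolarophile, so attack at the acyl chloride should outrun pyrazoline formation.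

Step 11
Reactants: 24 (DE diazo ketone); 11 (AB ethynyl ether)
Product: 29 dodeca-O-methyl pentamer with free C3–OH [2-methoxy-5-(ArAB-oxy)-3-(ArDE-oxy)phenol], via vinylketene 25 (not isolated), via vinylcyclobutenone 26 (not isolated), via dienylketene 27 (not isolated), via cyclohexadienone 28 (not isolated)
Conditions: hν (medium-pressure Hg lamp, Pyrex filter, >300 nm), 11 (2 equiv), degassed ClCH2CH2Cl, rt; then 80 °C in the dark
Reagents that add atoms: none
Why: Light above 300 nm, where the diazo ketone should be the only strong absorber, expels N2 and the alkenyl group migrates (photochemical Wolff rearrangement) to give vinylketene 25, whose carbonyl carbon is attacked by the nucleophilic CH terminus of ynol ether 11 in a regioselective [2+2] cycloaddition that forms C2–C3 and C1–C6 and gives vinylcyclobutenone 26. Reversible conrotatory 4π opening of 26 on warming delivers dienylketene 27, and ring C then closes by thermal disrotatory 6π electrocyclisation (bond C3–C4) to cyclohexadienone 28, which tautomerises to the phenol. The closest known reaction type is the Danheiser benzannulation in its diazo ketone form with alkoxy- and siloxyalkynes, which gives resorcinol monoethers of this substitution pattern. No stereocentre remains, since the sp3 carbons of 26 and 28 are transient and racemic and the enol ether geometry is erased on aromatisation. The step needs regioselectivity in the [2+2] event, secured by the polarisation of the aryloxyalkyne (oxygen-stabilised positive charge at C1, nucleophilic CH at C2), and capture of the ketene before it dimerises, secured by the excess of 11 and the slow photochemical release of 25. The methoxy group trans to the diazoacetyl arm keeps the ketocarbene away from the ether oxygen and leaves the ring-closing terminus unhindered.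

Step 12
Reactants: 29 (dodeca-O-methyl pentamer)
Product: 30 Pseudopentafuhalol D
Conditions: BBr3 (excess), CH2Cl2, −78 °C to rt, Ar; then H2O, 0 °C; degassed solvents for isolation
Reagents that add atoms: none
Why: Cleavage of aryl methyl ethers by BBr3 (bromide attacks the methyl group of each boron-complexed ether), a reaction that leaves diaryl ether bonds intact, so all twelve methoxy groups should be converted into hydroxyls while the four aryl–O–aryl links survive; air is excluded to protect the pyrogallol-type rings.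

**Compound list**
1 | 2,4,6-trimethoxyphenol | COc1cc(OC)c(O)c(OC)c1 | starting material
2 | 2-fluoro-4,6-dimethoxybenzaldehyde | COc1cc(F)c(C=O)c(OC)c1 | starting material
3 | 2,4-dimethoxy-6-(2,4,6-trimethoxyphenoxy)benzaldehyde | COc1cc(OC)c(Oc2cc(OC)cc(OC)c2C=O)c(OC)c1 | intermediate
4 | 2,4-dimethoxy-6-(2,4,6-trimethoxyphenoxy)phenyl formate | COc1cc(OC)c(Oc2cc(OC)cc(OC)c2OC=O)c(OC)c1 | intermediate (not isolated)
5 | 2,4-dimethoxy-6-(2,4,6-trimethoxyphenoxy)phenol | COc1cc(OC)c(Oc2cc(OC)cc(OC)c2O)c(OC)c1 | intermediate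
6 | trichloroethylene | ClC=C(Cl)Cl | starting material
7 | dichloroacetylene | ClC#CCl | intermediate (not isolated)
8 | 2-[(E)-1,2-dichloroethenoxy]-1,5-dimethoxy-3-(2,4,6-trimethoxyphenoxy)benzene | COc1cc(OC)c(Oc2cc(OC)cc(OC)c2O/C(Cl)=C\Cl)c(OC)c1 | intermediate
9 | 2-(chloroethynyloxy)-1,5-dimethoxy-3-(2,4,6-trimethoxyphenoxy)benzene | COc1cc(OC)c(Oc2cc(OC)cc(OC)c2OC#CCl)c(OC)c1 | intermediate (not isolated)
10 | [2-(ArAB-oxy)ethynyl]lithium | COc1cc(OC)c(Oc2cc(OC)cc(OC)c2OC#C[Li])c(OC)c1 | intermediate (not isolated)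
11 | 2-(ethynyloxy)-1,5-dimethoxy-3-(2,4,6-trimethoxyphenoxy)benzene | COc1cc(OC)c(Oc2cc(OC)cc(OC)c2OC#C)c(OC)c1 | intermediate
12 | 3,4,5-trimethoxyphenol | COc1cc(O)cc(OC)c1OC | starting material
13 | 2-bromo-3,4,5-trimethoxybenzaldehyde | COc1cc(C=O)c(Br)c(OC)c1OC | starting material
14 | 3,4,5-trimethoxy-2-(3,4,5-trimethoxyphenoxy)benzaldehyde | O=Cc1cc(OC)c(OC)c(OC)c1Oc1cc(OC)c(OC)c(OC)c1 | intermediate
15 | 3,4,5-trimethoxy-2-(3,4,5-trimethoxyphenoxy)phenyl formate | O=COc1cc(OC)c(OC)c(OC)c1Oc1cc(OC)c(OC)c(OC)c1 | intermediate (not isolated)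
16 | 3,4,5-trimethoxy-2-(3,4,5-trimethoxyphenoxy)phenol | Oc1cc(OC)c(OC)c(OC)c1Oc1cc(OC)c(OC)c(OC)c1 | intermediate
17 | methyl bromoacetate | COC(=O)CBr | starting material
18 | methyl 2-[3,4,5-trimethoxy-2-(3,4,5-trimethoxyphenoxy)phenoxy]acetate | COC(=O)COc1cc(OC)c(OC)c(OC)c1Oc1cc(OC)c(OC)c(OC)c1 | intermediate
19 | sodium 3-methoxy-3-oxo-2-(ArDE-oxy)prop-1-en-1-olate (enolate geometry not fixed) | [Na+].[O-]C=C(Oc1cc(OC)c(OC)c(OC)c1Oc1cc(OC)c(OC)c(OC)c1)C(=O)OC | intermediate (not isolated)
20 | methyl (Z)-3-methoxy-2-(ArDE-oxy)prop-2-enoate | CO/C=C(\Oc1cc(OC)c(OC)c(OC)c1Oc1cc(OC)c(OC)c(OC)c1)C(=O)OC | intermediate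
21 | lithium (Z)-3-methoxy-2-(ArDE-oxy)prop-2-enoate | [Li+].CO/C=C(\Oc1cc(OC)c(OC)c(OC)c1Oc1cc(OC)c(OC)c(OC)c1)C(=O)[O-] | intermediate (not isolated)
22 | (Z)-3-methoxy-2-(ArDE-oxy)prop-2-enoic acid | CO/C=C(\Oc1cc(OC)c(OC)c(OC)c1Oc1cc(OC)c(OC)c(OC)c1)C(=O)O | intermediate
23 | (Z)-3-methoxy-2-(ArDE-oxy)prop-2-enoyl chloride | CO/C=C(\Oc1cc(OC)c(OC)c(OC)c1Oc1cc(OC)c(OC)c(OC)c1)C(=O)Cl | intermediate (not isolated)
24 | (Z)-1-diazo-4-methoxy-3-[3,4,5-trimethoxy-2-(3,4,5-trimethoxyphenoxy)phenoxy]but-3-en-2-one | CO/C=C(\Oc1cc(OC)c(OC)c(OC)c1Oc1cc(OC)c(OC)c(OC)c1)C(=O)C=[N+]=[N-] | intermediate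
25 | (Z)-4-methoxy-3-(ArDE-oxy)buta-1,3-dien-1-one | CO/C=C(\Oc1cc(OC)c(OC)c(OC)c1Oc1cc(OC)c(OC)c(OC)c1)C=C=O | intermediate (not isolated)
26 | (±)-3-(ArAB-oxy)-4-[(Z)-2-methoxy-1-(ArDE-oxy)ethenyl]cyclobut-2-en-1-one | COc1cc(OC)c(Oc2cc(OC)cc(OC)c2OC2=CC(=O)C2/C(Oc2cc(OC)c(OC)c(OC)c2Oc2cc(OC)c(OC)c(OC)c2)=C/OC)c(OC)c1 | intermediate (not isolated)
27 | (3E,5Z)-6-methoxy-3-(ArAB-oxy)-5-(ArDE-oxy)hexa-1,3,5-trien-1-one | COc1cc(OC)c(Oc2cc(OC)cc(OC)c2OC(/C=C=O)=C/C(Oc2cc(OC)c(OC)c(OC)c2Oc2cc(OC)c(OC)c(OC)c2)=C/OC)c(OC)c1 | intermediate (not isolated)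
28 | (±)-6-methoxy-3-(ArAB-oxy)-5-(ArDE-oxy)cyclohexa-2,4-dien-1-one | COc1cc(OC)c(Oc2cc(OC)cc(OC)c2OC2=CC(=O)C(OC)C(Oc3cc(OC)c(OC)c(OC)c3Oc3cc(OC)c(OC)c(OC)c3)=C2)c(OC)c1 | intermediate (not isolated)
29 | 2-methoxy-5-[2,4-dimethoxy-6-(2,4,6-trimethoxyphenoxy)phenoxy]-3-[3,4,5-trimethoxy-2-(3,4,5-trimethoxyphenoxy)phenoxy]phenol | COc1cc(OC)c(Oc2cc(OC)cc(OC)c2Oc2cc(O)c(OC)c(Oc3cc(OC)c(OC)c(OC)c3Oc3cc(OC)c(OC)c(OC)c3)c2)c(OC)c1 | intermediate
30 | Pseudopentafuhalol D | Oc1cc(O)c(Oc2cc(O)cc(O)c2Oc2cc(O)c(O)c(Oc3cc(O)c(O)c(O)c3Oc3cc(O)c(O)c(O)c3)c2)c(O)c1 | target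

**Summary**
Total step count: 12.
Longest linear sequence: 8 steps (steps 5 to 12); the AB branch (steps 1 to 4) joins in step 11.

**Steps most likely to fail**

Step 11. The terminal ethynyl ether may be lost by polymerisation or light-induced decomposition faster than it intercepts the vinylketene. Ketene dimerisation, capture of the ketene by ring D or acylation of the product phenol would then take over. The fallback sets out from 8. Lithium alkynyl ether 10 is quenched with Me3SiCl in place of methanol to give the C-trimethylsilyl ynol ether F1, a storable ketenophile in which oxygen and silicon polarise the triple bond in the same sense. Irradiation of 24 with F1 under the conditions of step 11 should then pass through vinylketene 25, the silylated vinylcyclobutenone F2, the silylated dienylketene F3 and the silylated cyclohexadienone F4 to the 2-silyl phenol F5. Protodesilylation with CF3CO2H in CH2Cl2 (ipso protonation of a carbon flanked by two oxygen-bearing carbons) comes back to the route at 29.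

Step 10. Diazomethane may add as a 1,3-dipole across the acryloyl double bond. HCl released during chloride formation may add to or isomerise the enol ether, and the acid chloride may acylate ring D intramolecularly. The fallback sets out from acid 22. Amide coupling with MeNHOMe·HCl (EDC·HCl, i-Pr2NEt, CH2Cl2) gives the Weinreb amide F6, and MeMgBr (THF, 0 °C) converts it into the methyl ketone F7. Detrifluoroacetylative diazo transfer (LiHMDS, THF, −78 °C; CF3CO2CH2CF3 to the trifluoroacetyl ketone F8, not isolated; then MsN3, Et3N, H2O, MeCN) comes back to the route at 24 without an acid chloride and without diazomethane.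

Step 12. Some of the twelve methyl ethers may remain uncleaved, and the pyrogallol-type rings may be oxidised by air during aqueous work-up and chromatography. The fallback sets out from 29. The crude BBr3 product is acetylated at once (Ac2O, pyridine, DMAP) to the air-stable trideca-O-acetate F9, which can be purified on silica gel away from partially methylated material. Acid-catalysed methanolysis (HCl from AcCl in degassed MeOH, Ar) comes back to the route at 30.

**Further compounds**
F1 | step 11 | trimethyl[2-(ArAB-oxy)ethynyl]silane | COc1cc(OC)c(Oc2cc(OC)cc(OC)c2OC#C[Si](C)(C)C)c(OC)c1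
F2 | step 11 | (±)-3-(ArAB-oxy)-4-[(Z)-2-methoxy-1-(ArDE-oxy)ethenyl]-2-(trimethylsilyl)cyclobut-2-en-1-one | COc1cc(OC)c(Oc2cc(OC)cc(OC)c2OC2=C([Si](C)(C)C)C(=O)C2/C(Oc2cc(OC)c(OC)c(OC)c2Oc2cc(OC)c(OC)c(OC)c2)=C/OC)c(OC)c1
F3 | step 11 | 6-methoxy-3-(ArAB-oxy)-5-(ArDE-oxy)-2-(trimethylsilyl)hexa-1,3,5-trien-1-one (C2 and C5 cis across C3=C4, methoxy cis to ArDE-oxy) | COc1cc(OC)c(Oc2cc(OC)cc(OC)c2OC(/C(=C=O)[Si](C)(C)C)=C/C(Oc2cc(OC)c(OC)c(OC)c2Oc2cc(OC)c(OC)c(OC)c2)=C/OC)c(OC)c1
F4 | step 11 | (±)-6-methoxy-3-(ArAB-oxy)-5-(ArDE-oxy)-2-(trimethylsilyl)cyclohexa-2,4-dien-1-one | COc1cc(OC)c(Oc2cc(OC)cc(OC)c2OC2=C([Si](C)(C)C)C(=O)C(OC)C(Oc3cc(OC)c(OC)c(OC)c3Oc3cc(OC)c(OC)c(OC)c3)=C2)c(OC)c1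
F5 | step 11 | 6-methoxy-3-(ArAB-oxy)-5-(ArDE-oxy)-2-(trimethylsilyl)phenol | COc1cc(OC)c(Oc2cc(OC)cc(OC)c2Oc2cc(Oc3cc(OC)c(OC)c(OC)c3Oc3cc(OC)c(OC)c(OC)c3)c(OC)c(O)c2[Si](C)(C)C)c(OC)c1
F6 | step 10 | (Z)-N,3-dimethoxy-N-methyl-2-(ArDE-oxy)prop-2-enamide | CO/C=C(\Oc1cc(OC)c(OC)c(OC)c1Oc1cc(OC)c(OC)c(OC)c1)C(=O)N(C)OC
F7 | step 10 | (Z)-4-methoxy-3-(ArDE-oxy)but-3-en-2-one | CO/C=C(\Oc1cc(OC)c(OC)c(OC)c1Oc1cc(OC)c(OC)c(OC)c1)C(C)=O
F8 | step 10 | (Z)-1,1,1-trifluoro-6-methoxy-5-(ArDE-oxy)hex-5-ene-2,4-dione | CO/C=C(\Oc1cc(OC)c(OC)c(OC)c1Oc1cc(OC)c(OC)c(OC)c1)C(=O)CC(=O)C(F)(F)F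
F9 | step 12 | Pseudopentafuhalol D trideca-O-acetate | CC(=O)Oc1cc(OC(C)=O)c(Oc2cc(OC(C)=O)cc(OC(C)=O)c2Oc2cc(OC(C)=O)c(OC(C)=O)c(Oc3cc(OC(C)=O)c(OC(C)=O)c(OC(C)=O)c3Oc3cc(OC(C)=O)c(OC(C)=O)c(OC(C)=O)c3)c2)c(OC(C)=O)c1
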